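**Retrosynthetic overview**

1. The ester bond is cut to give C15 alcohol 23 and ω‑silyloxy C32 acid 29; the acid comes from two C16 units by a copper‑catalysed Grignard coupling.
2. C17 is put on C8 through enol triflate 20 (Stille hydroxymethylation). The side chain C11–C15 comes from a vinylogous Mukaiyama–Michael addition to the C9 exo‑methylene enone 13, and C9 is set by protonation.
3. Ring A is made by a formal [3+3] annulation of (1S,5S)‑verbenone with 1,3‑bis(trimethylsilyl)propene: C10–C1 by conjugate allylation, C3–C4 by cation–allylsilane closure once the cyclobutane bond C7–C4 is cleaved.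
4. Enabling feature: in verbenone the C8 carbonyl activates C10 through the C9=C10 π bond and C4 through the strained σ bond C7–C4 of the cyclobutane C4–C5–C6–C7. These two carbons flank C5 and become the two fully substituted carbons of ring A, and the bicycle fixes C10 relative to C5.
5. Ring order: ring B (C5–C10) is the six‑membered ring of verbenone, set free when the four‑membered ring opens; ring A is closed in the key step.

Key step: step 2

Remark (numbering): labdane numbering of the target is used for every intermediate (decalin C1–C10, gem‑dimethyl on C4, C20 on C10, C17 on C8, side chain C11–C16 on C9); in verbenone C‑4 = C10, C‑6 = C4, C‑1 = C7, C‑2 = C8, C‑3 = C9, C‑5 = C5, C‑7 = C6.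
Assumption: the acyl part is read as 32‑hydroxydotriacontanoyl (31 chain carbons after the carbonyl carbon).

**Route**

Step 1
Reactants: 1 allyltrimethylsilane
Product: 3 (E)-1,3-bis(trimethylsilyl)prop-1-ene, via silylallyllithium 2 (not isolated)
Conditions: s-BuLi, TMEDA, THF, −78 to −30 °C; then Me3SiCl, −78 °C to rt
Reagents that add atoms: chlorotrimethylsilane, C[Si](C)(C)Cl
Why: Deprotonation gives a silyl‑stabilised allyl anion that should be silylated at the less hindered γ‑terminus to give the E isomer (allyl anion silylation).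

Step 2
Reactants: 4 (1S,5S)-(−)-verbenone; 3 (E)-1,3-bis(trimethylsilyl)prop-1-ene (1.5 equiv)
Product: 7 (4aR,8aR)-5,5,8a-trimethyl-3,4,4a,5,6,8a-hexahydronaphthalen-2(1H)-one, via silyl enol ether adduct 5 (not isolated), via ring-closed silyl enol ether 6 (not isolated)
Conditions: Tf2NH (0.1 equiv), CH2Cl2, −78 to −40 °C; then Tf2NH (1.1 equiv), −78 to −20 °C; aq. NaHCO3, then 1 M citric acid/THF, rt
Reagents that add atoms: none
Why: Proposed new method: Me3SiNTf2 formed from Tf2NH and 3 activates the enone, and 3 adds through its silyl‑bearing vinylic carbon to the β‑carbon C10 on the face anti to the gem‑dimethyl bridge (Hosomi–Sakurai conjugate allylation, the closest known type together with the carbonyl additions of 1,3‑disilylpropenes), which sets the C10 quaternary centre with C1 trans to C4 and gives silyl enol ether 5. Protonation of 5 at C9 by the stoichiometric acid produces a silyloxycarbenium ion at C8 that is discharged by heterolysis of the strained cyclobutane bond C7–C4 (the known acid‑induced cleavage of pinan‑2‑ones), releasing a tertiary cation at C4 and the C7=C8 enol ether. The new allylsilane captures this cation through its terminal carbon C3 in a 6‑endo, chair‑like closure of ring A (allylsilane‑terminated cation–olefin cyclisation) and loses silicon from C1 to leave the C1=C2 alkene; work‑up hydrolyses enol ether 6 to ketone 7. Because C1 and C4 sit trans on ring B they can bridge only diequatorially, so the ring fusion should be trans with the C10 methyl axial, while C5 is carried over from verbenone and C4 is not stereogenic. The step needs conjugate addition before ring opening and protonation of the enol ether before the allylsilane: the first is secured by adding the stoichiometric acid only after the catalytic stage (the saturated ketone can open only at C7–C4, the bond that gives a tertiary cation), the second by the much higher nucleophilicity of the silyl enol ether.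

Step 3
Reactants: 7 (4aR,8aR)-5,5,8a-trimethyl-3,4,4a,5,6,8a-hexahydronaphthalen-2(1H)-one
Product: 8 (4aR,8aS)-5,5,8a-trimethyloctahydronaphthalen-2(1H)-one
Conditions: H2 (1 atm), Pd/C (10 %), EtOAc, rt
Reagents that add atoms: none
Why: Heterogeneous hydrogenation should saturate the cis‑disubstituted C1=C2 alkene and leave the ketone untouched; no stereocentre is formed.

Step 4
Reactants: 8 (4aR,8aS)-5,5,8a-trimethyloctahydronaphthalen-2(1H)-one
Product: 9 (4aR,8aS)-5,5,8a-trimethyl-4a,5,6,7,8,8a-hexahydronaphthalen-2(1H)-one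
Conditions: 2-iodoxybenzoic acid (IBX), DMSO/toluene, 70 °C
Reagents that add atoms: none
Why: Dehydrogenation of the ketone through its enol (IBX dehydrogenation) can desaturate only C6–C7 because C10 is quaternary; the enone blocks C7 and directs later enolisation to C9.

Step 5
Reactants: 9 (4aR,8aS)-5,5,8a-trimethyl-4a,5,6,7,8,8a-hexahydronaphthalen-2(1H)-one
Product: 13 (4aR,8aR)-5,5,8a-trimethyl-1-methylidene-4a,5,6,7,8,8a-hexahydronaphthalen-2(1H)-one, via lithium dienolate 10 (not isolated), via Mannich base 11 (not isolated), via methiodide 12 (not isolated)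
Conditions: LiN(i-Pr)2, THF, −78 °C; [Me2N=CH2]I, −78 to 0 °C; then MeI, CH2Cl2, rt; then aq. NaHCO3, CH2Cl2, rt
Reagents that add atoms: N,N-dimethylmethyleneiminium iodide (Eschenmoser's salt), C=[N+](C)C.[I-]
Why: Kinetic deprotonation at the α′ carbon C9 (the only α‑CH2 left), Mannich alkylation and E1cB elimination of the quaternised amine should give the exocyclic methylene (Eschenmoser methylenation); the transient C9 stereocentre is erased.

Step 6
Reactants: 14 ethyl 3-methylbut-2-enoate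
Product: 16 [(1-ethoxy-3-methylbuta-1,3-dien-1-yl)oxy]trimethylsilane, via lithium dienolate 15 (not isolated)
Conditions: LiN(i-Pr)2, THF, −78 °C; then Me3SiCl, −78 °C to rt
Reagents that add atoms: chlorotrimethylsilane, C[Si](C)(C)Cl
Why: γ‑Deprotonation of the senecioate and O‑silylation of the lithium dienolate give the silyl ketene acetal (silyl dienolate formation).

Step 7
Reactants: 13 (4aR,8aR)-5,5,8a-trimethyl-1-methylidene-4a,5,6,7,8,8a-hexahydronaphthalen-2(1H)-one; 16 [(1-ethoxy-3-methylbuta-1,3-dien-1-yl)oxy]trimethylsilane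
Product: 18 ethyl (2E)-3-methyl-5-[(1S,4aR,8aR)-5,5,8a-trimethyl-2-oxo-1,2,4a,5,6,7,8,8a-octahydronaphthalen-1-yl]pent-2-enoate, via silyl dienol ether 17 (not isolated)
Conditions: Me3SiOTf (0.1 equiv), CH2Cl2, −78 °C; then 1 M citric acid/THF, 0 °C
Reagents that add atoms: none
Why: Vinylogous Mukaiyama–Michael addition: the silyl dienolate attacks through its γ‑carbon at the unhindered exocyclic CH2 (C11), the s‑trans diene giving the E‑enoate, and C‑protonation of the 2‑silyloxydiene at C9 from the face anti to the axial C10 methyl should set C9 with the side chain cis to that methyl.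

Step 8
Reactants: 18 ethyl (2E)-3-methyl-5-[(1S,4aR,8aR)-5,5,8a-trimethyl-2-oxo-1,2,4a,5,6,7,8,8a-octahydronaphthalen-1-yl]pent-2-enoate
Product: 20 ethyl (2E)-3-methyl-5-[(1S,4aR,8aR)-5,5,8a-trimethyl-2-[(trifluoromethanesulfonyl)oxy]-1,4,4a,5,6,7,8,8a-octahydronaphthalen-1-yl]pent-2-enoate, via lithium enolate 19 (not isolated)
Conditions: LiBH(s-Bu)3, THF, −78 °C; then PhNTf2, −78 to 0 °C
Reagents that add atoms: N-phenylbis(trifluoromethanesulfonimide), O=S(=O)(N(c1ccccc1)S(=O)(=O)C(F)(F)F)C(F)(F)F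
Why: Conjugate hydride delivery to C6 of the β‑unsubstituted cyclohexenone gives the C7=C8 lithium enolate regiospecifically, which is O‑sulfonylated (reductive enol triflate formation); C9 is not enolised and the β,β‑disubstituted enoate should be inert at −78 °C.

Step 9
Reactants: 20 ethyl (2E)-3-methyl-5-[(1S,4aR,8aR)-5,5,8a-trimethyl-2-[(trifluoromethanesulfonyl)oxy]-1,4,4a,5,6,7,8,8a-octahydronaphthalen-1-yl]pent-2-enoate
Product: 21 ethyl (2E)-5-[(1S,4aR,8aR)-2-(hydroxymethyl)-5,5,8a-trimethyl-1,4,4a,5,6,7,8,8a-octahydronaphthalen-1-yl]-3-methylpent-2-enoate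
Conditions: Bu3SnCH2OH, Pd(PPh3)4 (cat.), LiCl, 1,4-dioxane, 100 °C
Reagents that add atoms: (tributylstannyl)methanol, CCCC[Sn](CCCC)(CCCC)CO
Why: Stille coupling of the enol triflate with the hydroxymethylstannane puts C17 on C8 and keeps the C7=C8 alkene in place.

Step 10
Reactants: 21 ethyl (2E)-5-[(1S,4aR,8aR)-2-(hydroxymethyl)-5,5,8a-trimethyl-1,4,4a,5,6,7,8,8a-octahydronaphthalen-1-yl]-3-methylpent-2-enoate
Product: 22 ethyl (2E)-5-[(1S,4aR,8aR)-2-{[tert-butyl(dimethyl)silyl]oxymethyl}-5,5,8a-trimethyl-1,4,4a,5,6,7,8,8a-octahydronaphthalen-1-yl]-3-methylpent-2-enoate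
Conditions: t-BuMe2SiCl, imidazole, DMF, rt
Reagents that add atoms: tert-butyldimethylsilyl chloride, CC(C)(C)[Si](C)(C)Cl
Why: Silyl ether protection of the C17 alcohol keeps the two primary allylic alcohols differentiated for the esterification.

Step 11
Reactants: 22 ethyl (2E)-5-[(1S,4aR,8aR)-2-{[tert-butyl(dimethyl)silyl]oxymethyl}-5,5,8a-trimethyl-1,4,4a,5,6,7,8,8a-octahydronaphthalen-1-yl]-3-methylpent-2-enoate
Product: 23 (2E)-5-[(1S,4aR,8aR)-2-{[tert-butyl(dimethyl)silyl]oxymethyl}-5,5,8a-trimethyl-1,4,4a,5,6,7,8,8a-octahydronaphthalen-1-yl]-3-methylpent-2-en-1-ol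
Conditions: i-Bu2AlH, CH2Cl2, −78 °C; aq. KNaC4H4O6
Reagents that add atoms: none
Why: 1,2‑Reduction of the enoate by the aluminium hydride should give the C15 allylic alcohol with the E geometry retained; the silyl ether survives.

Step 12
Reactants: 24 16-bromohexadecan-1-ol
Product: 25 [(16-bromohexadecyl)oxy](tert-butyl)dimethylsilane
Conditions: t-BuMe2SiCl, imidazole, CH2Cl2, rt
Reagents that add atoms: tert-butyldimethylsilyl chloride, CC(C)(C)[Si](C)(C)Cl
Why: Silyl ether protection masks the alcohol before the Grignard reagent is formed.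

Step 13
Reactants: 25 [(16-bromohexadecyl)oxy](tert-butyl)dimethylsilane; 26 16-bromohexadecanoic acid
Product: 29 32-{[tert-butyl(dimethyl)silyl]oxy}dotriacontanoic acid, via Grignard reagent 27 (not isolated), via chloromagnesium carboxylate 28 (not isolated)
Conditions: 25, Mg, THF, 40 °C; 26, MeMgCl, THF, −20 °C; combine, Li2CuCl4 (cat.), −20 °C to rt; aq. citric acid
Reagents that add atoms: none
Why: Li2CuCl4‑catalysed coupling of the primary alkyl Grignard reagent with the primary bromide of the acid, protected in the flask as its magnesium salt, joins the two C16 units (copper‑catalysed sp3–sp3 Grignard cross‑coupling).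

Step 14
Reactants: 23 (2E)-5-[(1S,4aR,8aR)-2-{[tert-butyl(dimethyl)silyl]oxymethyl}-5,5,8a-trimethyl-1,4,4a,5,6,7,8,8a-octahydronaphthalen-1-yl]-3-methylpent-2-en-1-ol; 29 32-{[tert-butyl(dimethyl)silyl]oxy}dotriacontanoic acid
Product: 30 (2E)-5-[(1S,4aR,8aR)-2-{[tert-butyl(dimethyl)silyl]oxymethyl}-5,5,8a-trimethyl-1,4,4a,5,6,7,8,8a-octahydronaphthalen-1-yl]-3-methylpent-2-en-1-yl 32-{[tert-butyl(dimethyl)silyl]oxy}dotriacontanoate
Conditions: EDC·HCl, DMAP, CH2Cl2/THF, rt
Reagents that add atoms: none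
Why: Steglich esterification of the only free, unhindered primary alcohol with the carbodiimide‑activated acid.

Step 15
Reactants: 30 (2E)-5-[(1S,4aR,8aR)-2-{[tert-butyl(dimethyl)silyl]oxymethyl}-5,5,8a-trimethyl-1,4,4a,5,6,7,8,8a-octahydronaphthalen-1-yl]-3-methylpent-2-en-1-yl 32-{[tert-butyl(dimethyl)silyl]oxy}dotriacontanoate
Product: 31 (2E)-5-[(1S,4aR,8aR)-2-(hydroxymethyl)-5,5,8a-trimethyl-1,4,4a,5,6,7,8,8a-octahydronaphthalen-1-yl]-3-methylpent-2-en-1-yl 32-hydroxydotriacontanoate
Conditions: HF·pyridine, pyridine/THF, 0 °C to rt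
Reagents that add atoms: none
Why: Fluoride cleavage of both primary silyl ethers (desilylation) under buffered conditions should leave the allylic ester and the allylic alcohol untouched.

**Compound list**

1 | allyltrimethylsilane | C=CC[Si](C)(C)C | starting material
2 | [3-(trimethylsilyl)allyl]lithium | [Li]C/C=C/[Si](C)(C)C | intermediate
3 | (E)-1,3-bis(trimethylsilyl)prop-1-ene | C[Si](C)(C)C/C=C/[Si](C)(C)C | intermediate
4 | (1S,5S)-(−)-verbenone, (1S,5S)-4,6,6-trimethylbicyclo[3.1.1]hept-3-en-2-one | CC1=CC(=O)[C@H]2C[C@@H]1C2(C)C | starting material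
5 | trimethylsilyl enol ether of the conjugate adduct, 4,6,6-trimethyl-4-[1-(trimethylsilyl)prop-2-en-1-yl]-2-(trimethylsilyloxy)bicyclo[3.1.1]hept-2-ene; bridgeheads as in 4, new C–C bond anti to the gem-dimethyl bridge, epimers at the silyl-bearing carbon | C[Si](C)(C)OC1=C[C@](C)(C(C=C)[Si](C)(C)C)[C@@H]2C[C@H]1C2(C)C | intermediate
6 | trimethyl{[(4aR,8aR)-5,5,8a-trimethyl-1,4,4a,5,6,8a-hexahydronaphthalen-2-yl]oxy}silane | C[Si](C)(C)OC1=CC[C@@H]2C(C)(C)CC=C[C@@]2(C)C1 | intermediate
7 | (4aR,8aR)-5,5,8a-trimethyl-3,4,4a,5,6,8a-hexahydronaphthalen-2(1H)-one | O=C1CC[C@@H]2C(C)(C)CC=C[C@@]2(C)C1 | intermediate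
8 | (4aR,8aS)-5,5,8a-trimethyloctahydronaphthalen-2(1H)-one | O=C1CC[C@@H]2C(C)(C)CCC[C@@]2(C)C1 | intermediate
9 | (4aR,8aS)-5,5,8a-trimethyl-4a,5,6,7,8,8a-hexahydronaphthalen-2(1H)-one | O=C1C=C[C@@H]2C(C)(C)CCC[C@@]2(C)C1 | intermediate
10 | lithium dienolate of 9 (C8=C9 enolate) | [Li]OC=1C=C[C@@H]2C(C)(C)CCC[C@@]2(C)C=1 | intermediate
11 | Mannich base, 1-[(dimethylamino)methyl] derivative of 9 at C9, aminomethyl group anti to the C10 methyl (expected; centre removed in the same step) | CN(C)C[C@H]1C(=O)C=C[C@@H]2C(C)(C)CCC[C@@]12C | intermediate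
12 | methiodide of 11 | C[N+](C)(C)C[C@H]1C(=O)C=C[C@@H]2C(C)(C)CCC[C@@]12C.[I-] | intermediate
13 | (4aR,8aR)-5,5,8a-trimethyl-1-methylidene-4a,5,6,7,8,8a-hexahydronaphthalen-2(1H)-one | C=C1C(=O)C=C[C@@H]2C(C)(C)CCC[C@@]12C | intermediate
14 | ethyl 3-methylbut-2-enoate | CCOC(=O)C=C(C)C | starting material
15 | lithium dienolate of 14 | [Li]OC(OCC)=CC(C)=C | intermediate
16 | [(1-ethoxy-3-methylbuta-1,3-dien-1-yl)oxy]trimethylsilane | CCOC(=CC(C)=C)O[Si](C)(C)C | intermediate
17 | ethyl (2E)-3-methyl-5-{(4aR,8aR)-5,5,8a-trimethyl-2-[(trimethylsilyl)oxy]-4a,5,6,7,8,8a-hexahydronaphthalen-1-yl}pent-2-enoate | C/C(=C\C(=O)OCC)CCC1=C(O[Si](C)(C)C)C=C[C@@H]2C(C)(C)CCC[C@@]12C | intermediate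
18 | ethyl (2E)-3-methyl-5-[(1S,4aR,8aR)-5,5,8a-trimethyl-2-oxo-1,2,4a,5,6,7,8,8a-octahydronaphthalen-1-yl]pent-2-enoate | C/C(=C\C(=O)OCC)CC[C@@H]1C(=O)C=C[C@@H]2C(C)(C)CCC[C@@]12C | intermediate
19 | lithium enolate from conjugate reduction of 18 (C7=C8 enolate) | C/C(=C\C(=O)OCC)CC[C@@H]1C(O[Li])=CC[C@@H]2C(C)(C)CCC[C@@]12C | intermediate
20 | ethyl (2E)-3-methyl-5-[(1S,4aR,8aR)-5,5,8a-trimethyl-2-[(trifluoromethanesulfonyl)oxy]-1,4,4a,5,6,7,8,8a-octahydronaphthalen-1-yl]pent-2-enoate | C/C(=C\C(=O)OCC)CC[C@@H]1C(OS(=O)(=O)C(F)(F)F)=CC[C@@H]2C(C)(C)CCC[C@@]12C | intermediate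
21 | ethyl (2E)-5-[(1S,4aR,8aR)-2-(hydroxymethyl)-5,5,8a-trimethyl-1,4,4a,5,6,7,8,8a-octahydronaphthalen-1-yl]-3-methylpent-2-enoate | C/C(=C\C(=O)OCC)CC[C@@H]1C(CO)=CC[C@@H]2C(C)(C)CCC[C@@]12C | intermediate
22 | ethyl (2E)-5-[(1S,4aR,8aR)-2-{[tert-butyl(dimethyl)silyl]oxymethyl}-5,5,8a-trimethyl-1,4,4a,5,6,7,8,8a-octahydronaphthalen-1-yl]-3-methylpent-2-enoate | C/C(=C\C(=O)OCC)CC[C@@H]1C(CO[Si](C)(C)C(C)(C)C)=CC[C@@H]2C(C)(C)CCC[C@@]12C | intermediate
23 | (2E)-5-[(1S,4aR,8aR)-2-{[tert-butyl(dimethyl)silyl]oxymethyl}-5,5,8a-trimethyl-1,4,4a,5,6,7,8,8a-octahydronaphthalen-1-yl]-3-methylpent-2-en-1-ol | C/C(=C\CO)CC[C@@H]1C(CO[Si](C)(C)C(C)(C)C)=CC[C@@H]2C(C)(C)CCC[C@@]12C | intermediate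
24 | 16-bromohexadecan-1-ol | OCCCCCCCCCCCCCCCCBr | starting material
25 | [(16-bromohexadecyl)oxy](tert-butyl)dimethylsilane | CC(C)(C)[Si](C)(C)OCCCCCCCCCCCCCCCCBr | intermediate
26 | 16-bromohexadecanoic acid | OC(=O)CCCCCCCCCCCCCCCBr | starting material
27 | (16-{[tert-butyl(dimethyl)silyl]oxy}hexadecyl)magnesium bromide | CC(C)(C)[Si](C)(C)OCCCCCCCCCCCCCCCC[Mg]Br | intermediate
28 | chloromagnesium 16-bromohexadecanoate | Cl[Mg]OC(=O)CCCCCCCCCCCCCCCBr | intermediate
29 | 32-{[tert-butyl(dimethyl)silyl]oxy}dotriacontanoic acid | OC(=O)CCCCCCCCCCCCCCCCCCCCCCCCCCCCCCCO[Si](C)(C)C(C)(C)C | intermediate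
30 | (2E)-5-[(1S,4aR,8aR)-2-{[tert-butyl(dimethyl)silyl]oxymethyl}-5,5,8a-trimethyl-1,4,4a,5,6,7,8,8a-octahydronaphthalen-1-yl]-3-methylpent-2-en-1-yl 32-{[tert-butyl(dimethyl)silyl]oxy}dotriacontanoate | C/C(=C\COC(=O)CCCCCCCCCCCCCCCCCCCCCCCCCCCCCCCO[Si](C)(C)C(C)(C)C)CC[C@@H]1C(CO[Si](C)(C)C(C)(C)C)=CC[C@@H]2C(C)(C)CCC[C@@]12C | intermediate
31 | (2E)-5-[(1S,4aR,8aR)-2-(hydroxymethyl)-5,5,8a-trimethyl-1,4,4a,5,6,7,8,8a-octahydronaphthalen-1-yl]-3-methylpent-2-en-1-yl 32-hydroxydotriacontanoate (CNP0264179.1; 5R,9S,10R,13E in labdane numbering) | C/C(=C\COC(=O)CCCCCCCCCCCCCCCCCCCCCCCCCCCCCCCO)CC[C@@H]1C(CO)=CC[C@@H]2C(C)(C)CCC[C@@]12C | target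

**Step count and risks**

Total step count: 15. Longest linear sequence: 12 steps (steps 1, 2, 3, 4, 5, 7, 8, 9, 10, 11, 14, 15).

Steps most likely to fail:

Step 2 (Proposed new method). What may go wrong:
- ring opening or skeletal rearrangement of verbenone before the conjugate addition;
- protodesilylation of the allylsilane instead of protonation of the enol ether;
- sluggish cyclisation of the epimer whose C–Si bond cannot align with the developing cation;
- acid‑induced migration of the new C1=C2 alkene.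

Fallback (sets out from 4, comes back at 8; known reactions only): copper‑catalysed conjugate addition of allylmagnesium bromide to 4 (CuBr·SMe2, Me3SiCl, THF, −78 °C), anti to the gem‑dimethyl bridge, should give (1S,4S,5S)-4,6,6-trimethyl-4-(prop-2-en-1-yl)bicyclo[3.1.1]heptan-2-one F1. The known iodotrimethylsilane cleavage of the pinan‑2‑one cyclobutane followed by DBU should give (3S,4R)-3-methyl-3-(prop-2-en-1-yl)-4-(prop-1-en-2-yl)cyclohexan-1-one F2. Hydroboration of the monosubstituted alkene with 9‑BBN and iodination of the borane (I2, NaOMe) should give (3S,4R)-3-(3-iodopropyl)-3-methyl-4-(prop-1-en-2-yl)cyclohexan-1-one F3. A Mn(dpm)3/Ni(acac)2‑catalysed hydroalkylation (PhSiH3, K2CO3; hydrogen‑atom transfer to the isopropenyl group and capture of the tertiary radical by the alkylnickel species) then closes ring A at C3–C4 and gives 8 directly, so that step 3 falls away.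

Step 7. What may go wrong:
- attack of the dienolate through its α‑carbon instead of the γ‑carbon;
- poor E/Z control of the new trisubstituted alkene;
- poor facial selectivity of the protonation at C9, or later epimerisation there.

Fallback (sets out from 13, comes back at 18): Mukaiyama–Michael addition of 2‑(trimethylsilyloxy)propene to 13 (TiCl4, CH2Cl2, −78 °C, with the same face‑selective protonation at C9) should give (1S,4aR,8aR)-5,5,8a-trimethyl-1-(3-oxobutyl)-4a,5,6,7,8,8a-hexahydronaphthalen-2(1H)-one F4. Horner–Wadsworth–Emmons olefination of its unhindered methyl ketone with triethyl phosphonoacetate (NaH, THF) gives 18, the E isomer being separated from the minor Z isomer.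

Step 9. What may go wrong:
- slow transmetalation at the hindered enol triflate;
- competing reduction of the triflate to the alkene.

Fallback (sets out from 20, comes back at 21): palladium‑catalysed formylation of 20 (CO, Bu3SnH, Pd(PPh3)4, THF, 50 °C) should give ethyl (2E)-5-[(1S,4aR,8aR)-2-formyl-5,5,8a-trimethyl-1,4,4a,5,6,7,8,8a-octahydronaphthalen-1-yl]-3-methylpent-2-enoate F5. Luche reduction (NaBH4, CeCl3·7H2O, MeOH, −78 °C) reduces only the aldehyde and gives 21.

Further compounds
F1 | step 2 | (1S,4S,5S)-4,6,6-trimethyl-4-(prop-2-en-1-yl)bicyclo[3.1.1]heptan-2-one | C=CC[C@@]1(C)CC(=O)[C@H]2C[C@@H]1C2(C)C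
F2 | step 2 | (3S,4R)-3-methyl-3-(prop-2-en-1-yl)-4-(prop-1-en-2-yl)cyclohexan-1-one | C=CC[C@@]1(C)CC(=O)CC[C@@H]1C(C)=C
F3 | step 2 | (3S,4R)-3-(3-iodopropyl)-3-methyl-4-(prop-1-en-2-yl)cyclohexan-1-one | ICCC[C@@]1(C)CC(=O)CC[C@@H]1C(C)=C
F4 | step 7 | (1S,4aR,8aR)-5,5,8a-trimethyl-1-(3-oxobutyl)-4a,5,6,7,8,8a-hexahydronaphthalen-2(1H)-one | CC(=O)CC[C@@H]1C(=O)C=C[C@@H]2C(C)(C)CCC[C@@]12C
F5 | step 9 | ethyl (2E)-5-[(1S,4aR,8aR)-2-formyl-5,5,8a-trimethyl-1,4,4a,5,6,7,8,8a-octahydronaphthalen-1-yl]-3-methylpent-2-enoate | C/C(=C\C(=O)OCC)CC[C@@H]1C(C=O)=CC[C@@H]2C(C)(C)CCC[C@@]12C
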